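**Plan**

- Retrosynthesis: the two C5–prenyl bonds are cut first (dearomatising double C-alkylation of an acylphloroglucinol), then the C7–acyl bond (directed lithiation), then the two C–CH3 bonds of the carbinol (ester plus MeMgBr), and last O1–C2 and C2–C3 of the dihydrofuran.
- Enabling feature: C2 is a single carbon held between the ring oxygen O1 and the benzylic CH2 carbon C3. The ring O1–C2–C3–C3a–C7a can therefore be closed by delivering C2 as an ylide carbon to an o-quinone methide spanning O1, C7a, C3a and C3.
- Forward order: 2,4,6-trihydroxybenzaldehyde is differentiated (4-O-MOM, 2-O-TIPS) and converted into a benzylic trimethylammonium salt. Base unmasks the o-quinone methide, and a cinchona ammonium ylide made from methyl bromoacetate closes the dihydrofuran, the only ring formed; the carbocycle is the starting arene.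
- The ester then becomes the dimethylcarbinol, C7 is acylated, the phenols are freed, and C5 is prenylated twice, which dearomatises the carbocycle.
- Stereochemistry: the only stereocentre, C2 (R), is set in the annulation by the chiral ammonium leaving group and is not touched afterwards.

Key step: step 7

Assumption: the quinidine-derived ammonium salt of step 6 is taken to favour the (R)-configured ring closure; if the sense proves opposite, the pseudoenantiomeric quinine-derived salt would be used with no other change. The target is treated as the 4-keto-6-enol tautomer drawn.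

**Route**

Step 1
Reactants: 1 2,4,6-trihydroxybenzaldehyde
Product: 2 2,6-dihydroxy-4-(methoxymethoxy)benzaldehyde
Conditions: MOMCl (1.05 equiv), i-Pr2NEt, THF, 0 °C
Reagents that add atoms: chloromethyl methyl ether (MOMCl), COCCl
Why: Williamson-type MOM ether formation; the 4-OH is the most acidic hydroxyl and the only one not engaged with the formyl group, so one equivalent of MOMCl should alkylate it preferentially.

Step 2
Reactants: 2 2,6-dihydroxy-4-(methoxymethoxy)benzaldehyde
Product: 3 2-hydroxy-4-(methoxymethoxy)-6-(triisopropylsilyloxy)benzaldehyde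
Conditions: TIPSCl (1.1 equiv), imidazole, DMF, 0 °C to rt
Reagents that add atoms: chlorotriisopropylsilane (TIPSCl), CC(C)[Si](Cl)(C(C)C)C(C)C
Why: Silyl ether formation; the two hydroxyls are equivalent by symmetry, and after the first silylation the remaining one is locked in a hydrogen bond to the aldehyde, so the reaction should stop at the mono-TIPS ether, whose bulk later shields C5.

Step 3
Reactants: 3 2-hydroxy-4-(methoxymethoxy)-6-(triisopropylsilyloxy)benzaldehyde
Product: 5 2-[(dimethylamino)methyl]-5-(methoxymethoxy)-3-(triisopropylsilyloxy)phenol, via iminium zwitterion 4 (not isolated)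
Conditions: Me2NH (2 M in THF), AcOH, NaBH(OAc)3, DCE, rt
Reagents that add atoms: dimethylamine, CNC
Why: Reductive amination; the salicylaldehyde condenses with dimethylamine to the iminium phenoxide, which triacetoxyborohydride reduces to the phenolic Mannich base without passing through a benzylic alkoxide that could take up the neighbouring silyl group.

Step 4
Reactants: 5 2-[(dimethylamino)methyl]-5-(methoxymethoxy)-3-(triisopropylsilyloxy)phenol
Product: 6 [2-hydroxy-4-(methoxymethoxy)-6-(triisopropylsilyloxy)benzyl]trimethylammonium iodide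
Conditions: MeI (3 equiv), MeCN, rt, dark
Reagents that add atoms: iodomethane, CI
Why: Menshutkin N-alkylation; the tertiary amine is far more nucleophilic than the neutral phenol, giving a benzylic trimethylammonium salt that is a latent o-quinone methide and stays intact until the phenol is deprotonated.

Step 5
Reactants: 7 quinidine
Product: 8 9-O-methylquinidine
Conditions: NaH, DMF, 0 °C; MeI (1.05 equiv), 0 °C to rt
Reagents that add atoms: iodomethane, CI
Why: Williamson etherification of the C9 alkoxide; capping the hydroxyl removes the possibility of its lactonisation onto the ester arm of the ammonium salt under the basic conditions of the annulation.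

Step 6
Reactants: 8 9-O-methylquinidine; 9 methyl bromoacetate
Product: 10 N-(2-methoxy-2-oxoethyl)-9-O-methylquinidinium bromide (alkylated at the quinuclidine nitrogen)
Conditions: THF, rt
Reagents that add atoms: none
Why: Menshutkin quaternisation; the quinuclidine nitrogen is much more nucleophilic than the quinoline nitrogen, and the salt should precipitate from THF.

Step 7
Reactants: 6 [2-hydroxy-4-(methoxymethoxy)-6-(triisopropylsilyloxy)benzyl]trimethylammonium iodide; 10 N-(2-methoxy-2-oxoethyl)-9-O-methylquinidinium bromide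
Product: 14 methyl (2R)-6-(methoxymethoxy)-4-(triisopropylsilyloxy)-2,3-dihydro-1-benzofuran-2-carboxylate, via o-quinone methide 11 (not isolated), via ammonium ylide 12 (not isolated), via betaine 13 (not isolated)
Conditions: 10 (1.5 equiv), Cs2CO3 (4 equiv), CH2Cl2, 0 °C to rt; 6 added slowly as a CH2Cl2/MeCN solution
Reagents that add atoms: none
Why: Proposed new method: Cs2CO3 deprotonates phenol 6, whose phenoxide expels NMe3 to give o-quinone methide 11, and converts salt 10 into the ester-stabilised ylide 12; 1,4-addition of the ylide carbon to the exocyclic CH2 of 11 forms C2–C3 and re-aromatises to betaine 13. The phenoxide of 13 then displaces the quinuclidinium nitrogen at C2 in a 5-exo-tet SN2 closure that forms O1–C2 and the dihydrofuran ring, a formal (4+1) annulation overall. The closest known reactions are the cinchona ammonium ylide (4+1) annulations of in situ o-quinone methides carrying an aryl group on the methide carbon and the racemic pyridinium ylide annulations of unsubstituted o-quinone methides released from Mannich-base salts; what is new is enantiocontrol when the methide carbon is CH2 and C2 is the only stereocentre. In 13 the C2–H lies between ester and ammonium and should exchange quickly under carbonate, so the two epimers equilibrate and drain through the one whose SN2 transition state is less hindered by the alkaloid (Curtin–Hammett), the chiral leaving group thereby fixing (R) at C2. Regiochemistry is unambiguous because only one ortho oxygen is free; the chemoselectivity needed (ylide capture of 11 in preference to C-alkylation of another electron-rich phenoxide ring) is secured by keeping 11 dilute in an excess of ylide and by the flanking OTIPS and OMOM groups, and the product ester is not acidic enough to epimerise under carbonate in CH2Cl2.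

Step 8
Reactants: 14 methyl (2R)-6-(methoxymethoxy)-4-(triisopropylsilyloxy)-2,3-dihydro-1-benzofuran-2-carboxylate
Product: 16 2-[(2R)-6-(methoxymethoxy)-4-(triisopropylsilyloxy)-2,3-dihydro-1-benzofuran-2-yl]propan-2-ol, via methyl ketone 15 (not isolated)
Conditions: MeMgBr (3.5 equiv), THF, −20 to 0 °C; aq. NH4Cl
Reagents that add atoms: methylmagnesium bromide, C[Mg]Br
Why: Double Grignard addition to the ester through ketone 15; carbonyl addition at low temperature should outrun enolisation, so C2 keeps its configuration, and the aryl silyl ether and MOM acetal are inert to the reagent.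

Step 9
Reactants: 16 2-[(2R)-6-(methoxymethoxy)-4-(triisopropylsilyloxy)-2,3-dihydro-1-benzofuran-2-yl]propan-2-ol; 17 isovaleraldehyde (3-methylbutanal)
Product: 19 (1RS)-1-[(2R)-2-(2-hydroxypropan-2-yl)-6-(methoxymethoxy)-4-(triisopropylsilyloxy)-2,3-dihydro-1-benzofuran-7-yl]-3-methylbutan-1-ol, via aryllithium 18 (not isolated)
Conditions: n-BuLi (2.3 equiv), TMEDA, THF, −20 to 0 °C; then 17, −78 °C to rt
Reagents that add atoms: none
Why: Directed ortho-metalation; after the alkoxide has formed, n-BuLi should remove H7, the only ring hydrogen flanked by two coordinating oxygens (OMOM and ring O1), while H5 is shielded by the OTIPS group, and the aryllithium adds to the aldehyde to give a carbinol mixture whose new centre is erased in the next step.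

Step 10
Reactants: 19 (1RS)-1-[(2R)-2-(2-hydroxypropan-2-yl)-6-(methoxymethoxy)-4-(triisopropylsilyloxy)-2,3-dihydro-1-benzofuran-7-yl]-3-methylbutan-1-ol
Product: 20 1-[(2R)-2-(2-hydroxypropan-2-yl)-6-(methoxymethoxy)-4-(triisopropylsilyloxy)-2,3-dihydro-1-benzofuran-7-yl]-3-methylbutan-1-one
Conditions: Dess–Martin periodinane, pyridine, CH2Cl2, 0 °C to rt
Reagents that add atoms: none
Why: Dess–Martin oxidation of the secondary benzylic alcohol to the aryl ketone; the tertiary alcohol cannot be oxidised, and the pyridine buffer protects the acid-sensitive benzylic alcohol and MOM acetal.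

Step 11
Reactants: 20 1-[(2R)-2-(2-hydroxypropan-2-yl)-6-(methoxymethoxy)-4-(triisopropylsilyloxy)-2,3-dihydro-1-benzofuran-7-yl]-3-methylbutan-1-one
Product: 22 1-[(2R)-4,6-dihydroxy-2-(2-hydroxypropan-2-yl)-2,3-dihydro-1-benzofuran-7-yl]-3-methylbutan-1-one, via phenol 21 (not isolated)
Conditions: TBAF, THF, 0 °C; then 2 M HCl, MeOH, 40 °C
Reagents that add atoms: none
Why: Fluoride-mediated cleavage of the aryl silyl ether followed in the same flask by acid-catalysed acetal exchange of the MOM ether, which is assisted by the ortho carbonyl; the tertiary alcohol lies beta to the ring oxygen and should resist ionisation under these mild conditions.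

Step 12
Reactants: 22 1-[(2R)-4,6-dihydroxy-2-(2-hydroxypropan-2-yl)-2,3-dihydro-1-benzofuran-7-yl]-3-methylbutan-1-one; 23 prenyl bromide (1-bromo-3-methylbut-2-ene)
Product: 25 (2R)-6-hydroxy-2-(2-hydroxypropan-2-yl)-7-(3-methylbutanoyl)-5,5-bis(3-methylbut-2-en-1-yl)-2,3-dihydro-1-benzofuran-4(5H)-one, via monoprenyl phenol 24 (not isolated)
Conditions: NaOMe (3 equiv), 23 (2.3 equiv), MeOH, 0 °C to rt; dilute HCl work-up
Reagents that add atoms: none
Why: Dearomatising double C-alkylation of an acylphloroglucinol (lupulone-type prenylation); the phenoxide is alkylated in the protic medium at C5, the only unsubstituted ring carbon and the one flanked by two oxyanions, and a second alkylation at the same carbon creates the quaternary centre and leaves the vinylogous acid of the target, with C2 remote and unaffected.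

**Compound list**

1 | 2,4,6-trihydroxybenzaldehyde | O=Cc1c(O)cc(O)cc1O | starting material
2 | 2,6-dihydroxy-4-(methoxymethoxy)benzaldehyde | O=Cc1c(O)cc(OCOC)cc1O | intermediate
3 | 2-hydroxy-4-(methoxymethoxy)-6-(triisopropylsilyloxy)benzaldehyde | O=Cc1c(O)cc(OCOC)cc1O[Si](C(C)C)(C(C)C)C(C)C | intermediate
4 | 2-[(dimethyliminio)methyl]-5-(methoxymethoxy)-3-(triisopropylsilyloxy)phenolate, iminium zwitterion (not isolated) | C[N+](C)=Cc1c([O-])cc(OCOC)cc1O[Si](C(C)C)(C(C)C)C(C)C | intermediate
5 | 2-[(dimethylamino)methyl]-5-(methoxymethoxy)-3-(triisopropylsilyloxy)phenol | CN(C)Cc1c(O)cc(OCOC)cc1O[Si](C(C)C)(C(C)C)C(C)C | intermediate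
6 | [2-hydroxy-4-(methoxymethoxy)-6-(triisopropylsilyloxy)benzyl]trimethylammonium iodide | C[N+](C)(C)Cc1c(O)cc(OCOC)cc1O[Si](C(C)C)(C(C)C)C(C)C.[I-] | intermediate
7 | quinidine, (S)-[(1S,2R,4S,5R)-5-ethenyl-1-azabicyclo[2.2.2]octan-2-yl](6-methoxyquinolin-4-yl)methanol | COc1ccc2nccc([C@@H]([C@H]3C[C@@H]4CCN3C[C@@H]4C=C)O)c2c1 | starting material
8 | 9-O-methylquinidine | COc1ccc2nccc([C@@H]([C@H]3C[C@@H]4CCN3C[C@@H]4C=C)OC)c2c1 | intermediate
9 | methyl bromoacetate | COC(=O)CBr | starting material
10 | N-(2-methoxy-2-oxoethyl)-9-O-methylquinidinium bromide (quinuclidine N-alkylated) | COc1ccc2nccc([C@@H]([C@H]3C[C@@H]4CC[N@@+]3(CC(=O)OC)C[C@@H]4C=C)OC)c2c1.[Br-] | intermediate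
11 | 3-(methoxymethoxy)-6-methylidene-5-(triisopropylsilyloxy)cyclohexa-2,4-dien-1-one, o-quinone methide (not isolated) | C=C1C(=O)C=C(OCOC)C=C1O[Si](C(C)C)(C(C)C)C(C)C | intermediate
12 | ammonium ylide of 10, carbanion at the carbon between N+ and the ester (not isolated) | COc1ccc2nccc([C@@H]([C@H]3C[C@@H]4CC[N@@+]3([CH-]C(=O)OC)C[C@@H]4C=C)OC)c2c1 | intermediate
13 | phenoxide–ammonium betaine, both epimers at the ammonium-bearing carbon (not isolated) | COc1ccc2nccc([C@@H]([C@H]3C[C@@H]4CC[N@@+]3(C(Cc5c([O-])cc(OCOC)cc5O[Si](C(C)C)(C(C)C)C(C)C)C(=O)OC)C[C@@H]4C=C)OC)c2c1 | intermediate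
14 | methyl (2R)-6-(methoxymethoxy)-4-(triisopropylsilyloxy)-2,3-dihydro-1-benzofuran-2-carboxylate | COCOc1cc2O[C@@H](C(=O)OC)Cc2c(O[Si](C(C)C)(C(C)C)C(C)C)c1 | intermediate
15 | 1-[(2R)-6-(methoxymethoxy)-4-(triisopropylsilyloxy)-2,3-dihydro-1-benzofuran-2-yl]ethan-1-one (not isolated) | COCOc1cc2O[C@@H](C(C)=O)Cc2c(O[Si](C(C)C)(C(C)C)C(C)C)c1 | intermediate
16 | 2-[(2R)-6-(methoxymethoxy)-4-(triisopropylsilyloxy)-2,3-dihydro-1-benzofuran-2-yl]propan-2-ol | COCOc1cc2O[C@@H](C(C)(C)O)Cc2c(O[Si](C(C)C)(C(C)C)C(C)C)c1 | intermediate
17 | isovaleraldehyde (3-methylbutanal) | CC(C)CC=O | starting material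
18 | C7-lithio lithium alkoxide of 16 (not isolated) | COCOc1c([Li])c2O[C@@H](C(C)(C)O[Li])Cc2c(O[Si](C(C)C)(C(C)C)C(C)C)c1 | intermediate
19 | (1RS)-1-[(2R)-2-(2-hydroxypropan-2-yl)-6-(methoxymethoxy)-4-(triisopropylsilyloxy)-2,3-dihydro-1-benzofuran-7-yl]-3-methylbutan-1-ol | COCOc1c(C(O)CC(C)C)c2O[C@@H](C(C)(C)O)Cc2c(O[Si](C(C)C)(C(C)C)C(C)C)c1 | intermediate
20 | 1-[(2R)-2-(2-hydroxypropan-2-yl)-6-(methoxymethoxy)-4-(triisopropylsilyloxy)-2,3-dihydro-1-benzofuran-7-yl]-3-methylbutan-1-one | COCOc1c(C(=O)CC(C)C)c2O[C@@H](C(C)(C)O)Cc2c(O[Si](C(C)C)(C(C)C)C(C)C)c1 | intermediate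
21 | 1-[(2R)-4-hydroxy-2-(2-hydroxypropan-2-yl)-6-(methoxymethoxy)-2,3-dihydro-1-benzofuran-7-yl]-3-methylbutan-1-one (not isolated) | COCOc1c(C(=O)CC(C)C)c2O[C@@H](C(C)(C)O)Cc2c(O)c1 | intermediate
22 | 1-[(2R)-4,6-dihydroxy-2-(2-hydroxypropan-2-yl)-2,3-dihydro-1-benzofuran-7-yl]-3-methylbutan-1-one | Oc1c(C(=O)CC(C)C)c2O[C@@H](C(C)(C)O)Cc2c(O)c1 | intermediate
23 | prenyl bromide (1-bromo-3-methylbut-2-ene) | CC(C)=CCBr | starting material
24 | 1-[(2R)-4,6-dihydroxy-2-(2-hydroxypropan-2-yl)-5-(3-methylbut-2-en-1-yl)-2,3-dihydro-1-benzofuran-7-yl]-3-methylbutan-1-one (not isolated) | Oc1c(C(=O)CC(C)C)c2O[C@@H](C(C)(C)O)Cc2c(O)c1CC=C(C)C | intermediate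
25 | (2R)-6-hydroxy-2-(2-hydroxypropan-2-yl)-7-(3-methylbutanoyl)-5,5-bis(3-methylbut-2-en-1-yl)-2,3-dihydro-1-benzofuran-4(5H)-one | CC(C)=CCC1(CC=C(C)C)C(=O)C2=C(O[C@@H](C(C)(C)O)C2)C(C(=O)CC(C)C)=C1O | target

**Step count**

Total step count: 12.
Longest linear sequence: 10 steps (steps 1–4 and 7–12, from 1); steps 5 and 6 form a two-step side branch to salt 10.

**Steps most likely to fail**

1. Step 7 (carries the new-method label). The ring-closing displacement may discriminate the two interconverting betaine epimers poorly, giving low enantioselectivity. The o-quinone methide may also be consumed by C-alkylation of electron-rich phenoxide rings before the ylide captures it.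
Fallback, using known chemistry and setting the stereocentre by reagent-controlled epoxidation instead: setting out from 6, 2-methylprop-1-enylmagnesium bromide (2.5 equiv, THF, −78 to 0 °C) should release o-quinone methide 11 and add to its CH2 carbon. This would give 5-(methoxymethoxy)-2-(3-methylbut-2-en-1-yl)-3-(triisopropylsilyloxy)phenol F1. Acetylation (Ac2O, pyridine, DMAP) would give 5-(methoxymethoxy)-2-(3-methylbut-2-en-1-yl)-3-(triisopropylsilyloxy)phenyl acetate F2. Shi epoxidation with the L-fructose-derived enantiomer of the Shi ketone (Oxone, K2CO3, MeCN/dimethoxymethane/aqueous buffer, 0 °C) should then give 2-{[(2S)-3,3-dimethyloxiran-2-yl]methyl}-5-(methoxymethoxy)-3-(triisopropylsilyloxy)phenyl acetate F3. K2CO3 in MeOH would remove the acetate, and the phenoxide would open the epoxide at its secondary carbon (5-exo-tet, inversion) to deliver carbinol 16. The route is rejoined at 16, bypassing 14 and step 8.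

2. Step 12. O-prenylation may compete, the second alkylation may stall at the monoprenyl stage, or alkylation may occur at C3a instead of C5, so that little of the dearomatised product forms.
Fallback: setting out from 22, palladium-catalysed Tsuji–Trost allylation (allyl methyl carbonate, Pd(PPh3)4 cat., THF, rt) should be selective for carbon, because O-allyl products re-ionise under palladium. It would give the dearomatised (2R)-6-hydroxy-2-(2-hydroxypropan-2-yl)-7-(3-methylbutanoyl)-5,5-di(prop-2-en-1-yl)-2,3-dihydro-1-benzofuran-4(5H)-one F4. Double cross-metathesis with 2-methyl-2-butene (Grubbs second-generation catalyst, CH2Cl2, 40 °C) would convert both allyl groups into prenyl groups, arriving at 25.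

3. Step 9. Metalation may be slow in the presence of the lithium alkoxide, or may not be fully selective for H7 over H5, leading to regioisomeric acylation.
Fallback: setting out from 16, electrophilic bromination (NBS, MeCN, −20 °C) should occur at the less hindered C7. It would give 2-[(2R)-7-bromo-6-(methoxymethoxy)-4-(triisopropylsilyloxy)-2,3-dihydro-1-benzofuran-2-yl]propan-2-ol F5, whose regiochemistry can be checked and any isomer removed at this stable stage. Deprotonation of the alcohol and bromine–lithium exchange (n-BuLi, 2.2 equiv, THF, −78 °C) would generate aryllithium 18 regiospecifically, and addition of 17 would rejoin the route at 19.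

**Further compounds**

F1 | step 7 | 5-(methoxymethoxy)-2-(3-methylbut-2-en-1-yl)-3-(triisopropylsilyloxy)phenol | CC(C)=CCc1c(O)cc(OCOC)cc1O[Si](C(C)C)(C(C)C)C(C)C
F2 | step 7 | 5-(methoxymethoxy)-2-(3-methylbut-2-en-1-yl)-3-(triisopropylsilyloxy)phenyl acetate | CC(C)=CCc1c(OC(C)=O)cc(OCOC)cc1O[Si](C(C)C)(C(C)C)C(C)C
F3 | step 7 | 2-{[(2S)-3,3-dimethyloxiran-2-yl]methyl}-5-(methoxymethoxy)-3-(triisopropylsilyloxy)phenyl acetate | CC1(C)O[C@H]1Cc2c(OC(C)=O)cc(OCOC)cc2O[Si](C(C)C)(C(C)C)C(C)C
F4 | step 12 | (2R)-6-hydroxy-2-(2-hydroxypropan-2-yl)-7-(3-methylbutanoyl)-5,5-di(prop-2-en-1-yl)-2,3-dihydro-1-benzofuran-4(5H)-one | C=CCC1(CC=C)C(=O)C2=C(O[C@@H](C(C)(C)O)C2)C(C(=O)CC(C)C)=C1O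
F5 | step 9 | 2-[(2R)-7-bromo-6-(methoxymethoxy)-4-(triisopropylsilyloxy)-2,3-dihydro-1-benzofuran-2-yl]propan-2-ol | COCOc1c(Br)c2O[C@@H](C(C)(C)O)Cc2c(O[Si](C(C)C)(C(C)C)C(C)C)c1
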